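**Assumptions.** The SMILES defines the all‑trans, C2‑symmetric (2S,3R,4R,5S) isomer, and that is the compound made. The facial preference of chiral‑diene Rh catalysts on this new acceptor class is not established, so the ligand antipode that gives Re‑face arylation is to be fixed by experiment (both antipodes are available).

## Retrosynthetic overview

1. Target 6 ⇐ reduction of the two esters of the all‑trans diester 5; no stereocentre is touched.
2. Diester 5 ⇐ one‑pot, catalyst‑controlled double dearomative conjugate arylation (C2–Ar and C5–Ar bonds) of flat, achiral dimethyl furan‑3,4‑dicarboxylate 4. This step destroys both the aromaticity and the mirror symmetry of 4 and sets all four stereocentres.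
3. Aryl donor 3 ⇐ para C–H borylation of syringol 1, a cheap lignin‑derived phenol.
4. Ring order: no ring is built. The furan ring of 4 becomes the tetrahydrofuran ring of the target.

## Route

**Step 1**
Reactants: 1, syringol (2,6‑dimethoxyphenol); 2, bis(pinacolato)diboron.
Product: 3, 2,6‑dimethoxy‑4‑(4,4,5,5‑tetramethyl‑1,3,2‑dioxaborolan‑2‑yl)phenol.
Conditions: HBpin (1.1 equiv), THF, rt (caps ArOH as ArOBpin); then 2 (0.7 equiv), [Ir(cod)OMe]2 (1.5 mol%), dtbpy (3 mol%), 80 °C; MeOH/aq NH4Cl work‑up to cleave O–B.
Reagents that add atoms: bis(pinacolato)diboron, CC1(C)OB(OC1(C)C)B1OC(C)(C)C(C)(C)O1; pinacolborane, CC1(C)OBOC1(C)C (either can deliver the C–Bpin unit).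
Why: Ir‑catalysed, sterically controlled C–H borylation (Hartwig–Miyaura type) goes to C4, the only ring C–H not ortho to a substituent, and the phenol is masked in situ as its O‑Bpin ester and freed on work‑up; no stereocentre is formed.

**Step 2 (key step)**
Reactants: 4, dimethyl furan‑3,4‑dicarboxylate; 3 (3.0 equiv).
Product: 5, dimethyl (2S,3S,4S,5S)‑2,5‑bis(4‑hydroxy‑3,5‑dimethoxyphenyl)oxolane‑3,4‑dicarboxylate (all‑trans: aryls trans to each other, esters trans to each other, each aryl trans to the adjacent ester).
Conditions: [RhCl(C2H4)2]2 (2.5 mol%), (R,R)‑Ph‑bod* chiral diene (5.5 mol%; antipode if required), KOH (0.3 equiv), dioxane/H2O 10:1, 60 °C.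
Reagents that add atoms: none beyond reactant 3, which supplies both 4‑hydroxy‑3,5‑dimethoxyphenyl groups; water supplies only H.
Why: Proposed new method: an aryl–Rh(I)(diene*) species carbometalates the C2=C3 bond of 4 (a β‑alkoxy acrylate whose furan resonance energy is only about 16 kcal/mol) on the Re face of C2, water protonates the Rh oxa‑π‑allyl, and the now non‑aromatic β‑alkoxy acrylate C4=C5 of the 2‑aryl‑2,3‑dihydrofuran is arylated by the same catalyst on the Re face of C5, which lies on the opposite side of the ring, so catalyst control gives the 2,5‑trans (2S,5S) product with statistical (Horeau) enrichment of ee (the minor sense of addition is diverted into the separable 2,5‑cis diastereomer), while C3 and C4 are set by protonation and are the thermodynamic, epimerisable trans ester centres; the closest known reaction types are Hayashi–Miyaura asymmetric conjugate arylation of chromones, coumarins and 2,3‑dihydro‑4‑pyranones (β‑oxygenated, partly aromatic acceptors) and dearomative Michael/arylation reactions of electron‑poor heteroarenes such as 2‑nitrobenzofurans and nicotinate‑derived pyridinium salts.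

**Step 3**
Reactants: 5.
Product: 6, huazhongilexin, (2S,3R,4R,5S)‑2,5‑bis(4‑hydroxy‑3,5‑dimethoxyphenyl)‑3,4‑bis(hydroxymethyl)oxolane.
Conditions: LiAlH4 (6 equiv), THF, 0 °C → rt; Rochelle‑salt work‑up.
Reagents that add atoms: none.
Why: Ester reduction by LiAlH4 (the two phenols are carried as aluminium phenoxides, hence the excess) leaves all four C–H stereocentres untouched; the C3/C4 descriptors change from S to R only because CH2OH ranks below C2/C5 whereas CO2Me ranks above them.

## Compound list

1 | syringol (2,6‑dimethoxyphenol) | COc1cccc(OC)c1O | starting material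
2 | bis(pinacolato)diboron | CC1(C)OB(OC1(C)C)B1OC(C)(C)C(C)(C)O1 | starting material
3 | 2,6‑dimethoxy‑4‑(pinacolboryl)phenol | COc1cc(B2OC(C)(C)C(C)(C)O2)cc(OC)c1O | intermediate
4 | dimethyl furan‑3,4‑dicarboxylate | COC(=O)c1cocc1C(=O)OC | starting material
5 | dimethyl (2S,3S,4S,5S)‑2,5‑bis(4‑hydroxy‑3,5‑dimethoxyphenyl)oxolane‑3,4‑dicarboxylate | COc1cc([C@H]2O[C@H](c3cc(OC)c(O)c(OC)c3)[C@@H](C(=O)OC)[C@@H]2C(=O)OC)cc(OC)c1O | intermediate
6 | huazhongilexin | COc1cc([C@H]2O[C@H](c3cc(OC)c(O)c(OC)c3)[C@@H](CO)[C@@H]2CO)cc(OC)c1O | target

## Totals and risks

Total steps: 3. Longest linear sequence: 3 (1 → 3 → 5 → 6).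

Steps most likely to fail, in order:

1. **Step 2.** This is unprecedented chemistry. The likely failure modes are:
   - no insertion into the aromatic, α‑branched β‑alkoxy acrylate;
   - E1cB ring opening of the mono‑adduct, or its isomerisation to the 2,5‑dihydrofuran;
   - protodeboronation of the electron‑rich boronate;
   - substrate control eroding the 2,5‑trans selectivity;
   - partial cis C3/C4 epimers (these can be converged with catalytic DBU in MeOH at rt).

   Fallback: separate arylation from dearomatisation. Pd‑catalysed C2/C5 C–H diarylation of 4 with 4‑bromo‑2,6‑dimethoxyphenyl pivalate gives the flat 2,5‑diarylfuran diester. Reductive dearomatisation (Mg/MeOH or SmI2–H2O conjugate reduction) followed by HCl/MeOH equilibration of the benzylic centres through the p‑hydroxybenzyl cation gives racemic all‑trans 5. After reduction, the enantiomers are separated by lipase‑mediated acylation of the diol or preparative chiral chromatography.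

2. **Step 3.** The phenoxide aluminates may be poorly soluble, and a p‑phenoxide could open the benzylic ether via a quinone methide, which hydride would then reduce.
   Fallback: change the protecting‑group strategy. Carry the aryl donor as its O‑benzyl ether from step 1 (borylate 2‑benzyloxy‑1,3‑dimethoxybenzene), reduce the neutral diester, and finish with a short Pd/C hydrogenolysis.

3. **Step 1.** O‑Borylation may be incomplete, or the catalyst may be inhibited by the free phenol.
   Fallback: para‑bromination of syringol with NBS, then Pd‑catalysed Miyaura borylation of 4‑bromo‑2,6‑dimethoxyphenol with B2pin2.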